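Ring A is opened at its C1–C2 bond. It carries oxygen on C3 and C5, meta to each other and to the bridge carbon C1, which is the alternating pattern of a folded tetraketide, so it can be unfolded to a linear 3,5,7-trioxo ester. In one operation the key step releases this chain from a dioxinone, closes ring A by intramolecular aldol addition and aromatises it to a resorcylate. Its precursor is a diketo-dioxinone that already holds the two-carbon bridge and ring B, with O4 as a benzyl ether and O3 as a methoxymethyl ether, so that the late acetate needs no selectivity. Prenyl enters afterwards by lithiation between the two methoxy groups.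

Key step: step 8

Remark: the target has no stereocentre, and its only alkene carries two identical methyl groups, so no configuration has to be set. Ring A is numbered from the bridge carbon C1 (OMe on C3 and C5, prenyl on C4). Ring B is numbered from its bridge carbon C1 (OMe on C2, OH on C3, OAc on C4). The open chain of 13 is numbered from the ester carbon C1 to C9.

Step 1
Reactants: 1 2,3,4-trihydroxybenzaldehyde
Product: 2 4-(benzyloxy)-2,3-dihydroxybenzaldehyde
Conditions: BnBr (1.05 equiv), NaHCO3, NaI (cat.), DMF, 40 °C
Reagents that add atoms: benzyl bromide, BrCc1ccccc1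
Why: Williamson etherification in which the 4-hydroxyl, para to the formyl group and by far the most acidic phenol, is the only one ionised by hydrogencarbonate, so one equivalent of benzyl bromide should be taken up at O4.

Step 2
Reactants: 2 4-(benzyloxy)-2,3-dihydroxybenzaldehyde
Product: 3 4-(benzyloxy)-2-hydroxy-3-(methoxymethoxy)benzaldehyde
Conditions: NaH (2.2 equiv), THF/DMF, 0 °C; MOMCl (1.0 equiv), 0 °C; aq. NH4Cl
Reagents that add atoms: chloromethyl methyl ether, COCCl
Why: Williamson alkylation of the dianion, in which the 3-phenoxide is neither conjugated with nor chelated to the formyl group and is therefore the more nucleophilic oxygen, so the single equivalent of chloride should go to O3 and O2 should return as the hydrogen-bonded phenol on work-up.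

Step 3
Reactants: 3 4-(benzyloxy)-2-hydroxy-3-(methoxymethoxy)benzaldehyde
Product: 4 4-(benzyloxy)-2-methoxy-3-(methoxymethoxy)benzaldehyde
Conditions: MeI (3 equiv), K2CO3, DMF, 40 °C
Reagents that add atoms: iodomethane, CI
Why: Williamson methylation of the one remaining phenol, whose hydrogen bond to the aldehyde is overcome by carbonate in warm DMF; the benzyl ether and the acetal are inert to base.

Step 4
Reactants: 4 4-(benzyloxy)-2-methoxy-3-(methoxymethoxy)benzaldehyde
Product: 5 (2E)-3-[4-(benzyloxy)-2-methoxy-3-(methoxymethoxy)phenyl]-N-methoxy-N-methylprop-2-enamide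
Conditions: (EtO)2P(O)CH2C(O)N(OMe)Me, NaH, THF, 0 °C to rt
Reagents that add atoms: diethyl {2-[methoxy(methyl)amino]-2-oxoethyl}phosphonate, CCOP(=O)(CC(=O)N(C)OC)OCC
Why: Horner–Wadsworth–Emmons olefination with the stabilised phosphonate anion should give the E enamide and brings in the whole acyl unit already as a Weinreb amide.

Step 5
Reactants: 5 (2E)-3-[4-(benzyloxy)-2-methoxy-3-(methoxymethoxy)phenyl]-N-methoxy-N-methylprop-2-enamide
Product: 6 3-[4-(benzyloxy)-2-methoxy-3-(methoxymethoxy)phenyl]-N-methoxy-N-methylpropanamide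
Conditions: H2 (1 atm), Pd/C, 2,2′-bipyridyl (0.5 equiv), MeOH/EtOAc, rt
Reagents that add atoms: none
Why: Heterogeneous hydrogenation of the conjugated alkene on palladium poisoned with 2,2′-bipyridyl, an additive known to suppress hydrogenolysis of phenolic benzyl ethers while alkenes are still reduced; the N–O bond and the acetal should not be touched.

Step 6
Reactants: 7 2,2,6-trimethyl-4H-1,3-dioxin-4-one
Product: 9 2,2-dimethyl-6-(2-oxopropyl)-4H-1,3-dioxin-4-one, via lithium dienolate 8 (not isolated)
Conditions: 7 (2 equiv), LiN(SiMe3)2 (2 equiv), THF, −78 °C; AcCl (1 equiv), −78 °C; aq. NH4Cl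
Reagents that add atoms: acetyl chloride, CC(=O)Cl
Why: Deprotonation of the 6-methyl group of the vinylogous ester gives dienolate 8, which is C-acylated at its terminal carbon by acetyl chloride (crossed Claisen acylation); the second equivalent of dienolate absorbs the more acidic product, which is why 7 and the base are used in twofold amount.

Step 7
Reactants: 9 2,2-dimethyl-6-(2-oxopropyl)-4H-1,3-dioxin-4-one, 6 3-[4-(benzyloxy)-2-methoxy-3-(methoxymethoxy)phenyl]-N-methoxy-N-methylpropanamide
Product: 11 6-{6-[4-(benzyloxy)-2-methoxy-3-(methoxymethoxy)phenyl]-2,4-dioxohexyl}-2,2-dimethyl-4H-1,3-dioxin-4-one, via dilithium dienolate 10 (not isolated)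
Conditions: LiN(i-Pr)2 (2.2 equiv), THF, −78 °C; then 6, −78 to −30 °C; aq. NH4Cl
Reagents that add atoms: none
Why: Claisen-type C-acylation in which dianion 10 reacts at its terminal, more basic carbon with the Weinreb amide, whose chelated tetrahedral adduct survives until work-up and so should prevent over-addition and proton transfer to the product.

Step 8
Reactants: 11 6-{6-[4-(benzyloxy)-2-methoxy-3-(methoxymethoxy)phenyl]-2,4-dioxohexyl}-2,2-dimethyl-4H-1,3-dioxin-4-one
Product: 14 methyl 6-{2-[4-(benzyloxy)-2-methoxy-3-(methoxymethoxy)phenyl]ethyl}-2,4-dihydroxybenzoate, via acylketene 12 (not isolated), via methyl trioxo ester 13 (not isolated)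
Conditions: MeOH (10 equiv), PhMe, 110 °C (sealed tube); then Cs2CO3, MeOH, rt; aq. NH4Cl
Reagents that add atoms: methanol, CO
Why: At 110 °C the dioxinone should lose acetone by a retro-[4+2] reaction to give acylketene 12, which the excess methanol captures as β-keto ester 13 before an enol oxygen can lactonise it to a pyranone. Carbonate then enolises 13 reversibly, the C2 enolate adds to the C7 ketone to form the C1–C2 bond of ring A, and loss of water followed by two enolisations gives the aromatic resorcylate. The closest known reaction type is the biomimetic aldol aromatisation of dioxinone-masked 3,5,7-triketo esters to 6-alkyl-β-resorcylates. Ring A closes in the 6-(enolendo)-exo-trig mode when the nucleophile is written as the C2=C3 ketone enolate (6-(enolexo)-exo-trig through the ester-enolate form), and both modes are allowed. No stereocentre is formed. The selectivity needed is aldol over Claisen closure and O-acylation: C4 and C6 are more acidic than C2, but their enolates can only make four-membered rings with the ketones or attack the poorly electrophilic methyl ester; C8, the only other carbon placed for a six-membered aldol, is a simple ketone α-carbon that carbonate does not enolise, and aromatisation makes the C2-to-C7 closure irreversible.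

Step 9
Reactants: 14 methyl 6-{2-[4-(benzyloxy)-2-methoxy-3-(methoxymethoxy)phenyl]ethyl}-2,4-dihydroxybenzoate
Product: 16 5-{2-[4-(benzyloxy)-2-methoxy-3-(methoxymethoxy)phenyl]ethyl}benzene-1,3-diol, via resorcylic acid 15 (not isolated)
Conditions: KOH (aq.), MeOH, 110 °C (sealed tube, degassed); then NaH2PO4 (aq.) to pH 6
Reagents that add atoms: none
Why: Saponification followed by protodecarboxylation of the 2,4-dihydroxybenzoate, whose electron-rich ring is protonated at the carboxyl-bearing carbon so that CO2 leaves on heating; both ether protecting groups are stable to hydroxide, and loss of the carboxyl makes C2 and C6 of ring A equivalent, so the only position between two oxygens is the future prenyl site.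

Step 10
Reactants: 16 5-{2-[4-(benzyloxy)-2-methoxy-3-(methoxymethoxy)phenyl]ethyl}benzene-1,3-diol
Product: 17 1-(benzyloxy)-4-[2-(3,5-dimethoxyphenyl)ethyl]-3-methoxy-2-(methoxymethoxy)benzene
Conditions: MeI (3 equiv), K2CO3, DMF, rt
Reagents that add atoms: iodomethane, CI
Why: Williamson methylation of the two equivalent resorcinol hydroxyls, which needs no selectivity because ring B carries no free phenol at this stage.

Step 11
Reactants: 17 1-(benzyloxy)-4-[2-(3,5-dimethoxyphenyl)ethyl]-3-methoxy-2-(methoxymethoxy)benzene
Product: 18 4-[2-(3,5-dimethoxyphenyl)ethyl]-3-methoxy-2-(methoxymethoxy)phenol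
Conditions: H2 (1 atm), Pd/C, EtOAc/MeOH, rt
Reagents that add atoms: none
Why: Hydrogenolysis of the benzyl aryl ether on palladium, placed before any alkene is present; the methyl ethers and the methoxymethyl acetal are stable to these conditions.

Step 12
Reactants: 18 4-[2-(3,5-dimethoxyphenyl)ethyl]-3-methoxy-2-(methoxymethoxy)phenol, 19 prenyl bromide (1-bromo-3-methylbut-2-ene)
Product: 21 4-{2-[3,5-dimethoxy-4-(3-methylbut-2-en-1-yl)phenyl]ethyl}-3-methoxy-2-(methoxymethoxy)phenol, via dilithio species 20 (not isolated)
Conditions: n-BuLi (2.3 equiv), THF, 0 °C to rt; then 19 (1.05 equiv), −78 to 0 °C; aq. NH4Cl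
Reagents that add atoms: none
Why: Directed ortho-metalation in which the first equivalent of n-BuLi turns the phenol into its lithium salt (this deactivates ring B, whose acetal oxygen has no ortho hydrogen), the second removes the ring A hydrogen flanked by both methoxy groups, and the aryllithium should displace bromide from the primary carbon of 19 faster than the phenoxide can, which fixes prenyl on C4 of ring A and avoids the C- versus O- and site ambiguity of a Friedel–Crafts-type prenylation of a free resorcinol.

Step 13
Reactants: 21 4-{2-[3,5-dimethoxy-4-(3-methylbut-2-en-1-yl)phenyl]ethyl}-3-methoxy-2-(methoxymethoxy)phenol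
Product: 22 4-{2-[3,5-dimethoxy-4-(3-methylbut-2-en-1-yl)phenyl]ethyl}-3-methoxy-2-(methoxymethoxy)phenyl acetate
Conditions: Ac2O, pyridine, DMAP (cat.), CH2Cl2, 0 °C to rt
Reagents that add atoms: acetic anhydride, CC(=O)OC(C)=O
Why: DMAP-catalysed acetyl transfer to the only free hydroxyl; O3 is still masked, so the acetate can only go to O4.

Step 14
Reactants: 22 4-{2-[3,5-dimethoxy-4-(3-methylbut-2-en-1-yl)phenyl]ethyl}-3-methoxy-2-(methoxymethoxy)phenyl acetate
Product: 24 4-{2-[3,5-dimethoxy-4-(3-methylbut-2-en-1-yl)phenyl]ethyl}-2-hydroxy-3-methoxyphenyl acetate, via aryl trimethylsilyl ether 23 (not isolated)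
Conditions: Me3SiOTf (2 equiv), 2,2′-bipyridyl (3 equiv), MeCN, 0 °C to rt; then H2O
Reagents that add atoms: none
Why: Silyl triflate–bipyridyl cleavage of an aromatic methoxymethyl ether, in which the buffered aprotic reagent should convert the acetal into silyl ether 23 without free acid, so that the aryl acetate is not solvolysed and the trisubstituted alkene is not protonated, and water then hydrolyses 23 to the phenol at neutral pH, which limits acetyl migration to O3.

Compound list
1 | 2,3,4-trihydroxybenzaldehyde | O=Cc1ccc(O)c(O)c1O | starting material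
2 | 4-(benzyloxy)-2,3-dihydroxybenzaldehyde | O=Cc1ccc(OCc2ccccc2)c(O)c1O | intermediate
3 | 4-(benzyloxy)-2-hydroxy-3-(methoxymethoxy)benzaldehyde | O=Cc1ccc(OCc2ccccc2)c(OCOC)c1O | intermediate
4 | 4-(benzyloxy)-2-methoxy-3-(methoxymethoxy)benzaldehyde | O=Cc1ccc(OCc2ccccc2)c(OCOC)c1OC | intermediate
5 | (2E)-3-[4-(benzyloxy)-2-methoxy-3-(methoxymethoxy)phenyl]-N-methoxy-N-methylprop-2-enamide | CON(C)C(=O)/C=C/c1ccc(OCc2ccccc2)c(OCOC)c1OC | intermediate
6 | 3-[4-(benzyloxy)-2-methoxy-3-(methoxymethoxy)phenyl]-N-methoxy-N-methylpropanamide | CON(C)C(=O)CCc1ccc(OCc2ccccc2)c(OCOC)c1OC | intermediate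
7 | 2,2,6-trimethyl-4H-1,3-dioxin-4-one | CC1=CC(=O)OC(C)(C)O1 | starting material
8 | lithium 2,2-dimethyl-6-methylidene-6H-1,3-dioxin-4-olate (lithium dienolate of 7) | [Li]OC1=CC(=C)OC(C)(C)O1 | intermediate (not isolated)
9 | 2,2-dimethyl-6-(2-oxopropyl)-4H-1,3-dioxin-4-one | CC(=O)CC1=CC(=O)OC(C)(C)O1 | intermediate
10 | dilithium 4-(2,2-dimethyl-4-oxido-1,3-dioxin-6-ylidene)but-1-en-2-olate (dilithium dienolate of 9) | C=C(O[Li])C=C1C=C(O[Li])OC(C)(C)O1 | intermediate (not isolated)
11 | 6-{6-[4-(benzyloxy)-2-methoxy-3-(methoxymethoxy)phenyl]-2,4-dioxohexyl}-2,2-dimethyl-4H-1,3-dioxin-4-one | CC1(C)OC(=O)C=C(CC(=O)CC(=O)CCc2ccc(OCc3ccccc3)c(OCOC)c2OC)O1 | intermediate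
12 | 9-[4-(benzyloxy)-2-methoxy-3-(methoxymethoxy)phenyl]non-1-ene-1,3,5,7-tetrone (acylketene) | O=C=CC(=O)CC(=O)CC(=O)CCc1ccc(OCc2ccccc2)c(OCOC)c1OC | intermediate (not isolated)
13 | methyl 9-[4-(benzyloxy)-2-methoxy-3-(methoxymethoxy)phenyl]-3,5,7-trioxononanoate | COC(=O)CC(=O)CC(=O)CC(=O)CCc1ccc(OCc2ccccc2)c(OCOC)c1OC | intermediate (not isolated)
14 | methyl 6-{2-[4-(benzyloxy)-2-methoxy-3-(methoxymethoxy)phenyl]ethyl}-2,4-dihydroxybenzoate | COC(=O)c1c(O)cc(O)cc1CCc1ccc(OCc2ccccc2)c(OCOC)c1OC | intermediate
15 | 6-{2-[4-(benzyloxy)-2-methoxy-3-(methoxymethoxy)phenyl]ethyl}-2,4-dihydroxybenzoic acid (present as its potassium salt) | OC(=O)c1c(O)cc(O)cc1CCc1ccc(OCc2ccccc2)c(OCOC)c1OC | intermediate (not isolated)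
16 | 5-{2-[4-(benzyloxy)-2-methoxy-3-(methoxymethoxy)phenyl]ethyl}benzene-1,3-diol | Oc1cc(O)cc(CCc2ccc(OCc3ccccc3)c(OCOC)c2OC)c1 | intermediate
17 | 1-(benzyloxy)-4-[2-(3,5-dimethoxyphenyl)ethyl]-3-methoxy-2-(methoxymethoxy)benzene | COc1cc(OC)cc(CCc2ccc(OCc3ccccc3)c(OCOC)c2OC)c1 | intermediate
18 | 4-[2-(3,5-dimethoxyphenyl)ethyl]-3-methoxy-2-(methoxymethoxy)phenol | COc1cc(OC)cc(CCc2ccc(O)c(OCOC)c2OC)c1 | intermediate
19 | prenyl bromide (1-bromo-3-methylbut-2-ene) | CC(C)=CCBr | starting material
20 | dilithio derivative of 18 (lithium phenoxide at O4 of ring B, aryllithium at C4 of ring A) | [Li]Oc1ccc(CCc2cc(OC)c([Li])c(OC)c2)c(OC)c1OCOC | intermediate (not isolated)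
21 | 4-{2-[3,5-dimethoxy-4-(3-methylbut-2-en-1-yl)phenyl]ethyl}-3-methoxy-2-(methoxymethoxy)phenol | COc1cc(CCc2ccc(O)c(OCOC)c2OC)cc(OC)c1CC=C(C)C | intermediate
22 | 4-{2-[3,5-dimethoxy-4-(3-methylbut-2-en-1-yl)phenyl]ethyl}-3-methoxy-2-(methoxymethoxy)phenyl acetate | COc1cc(CCc2ccc(OC(C)=O)c(OCOC)c2OC)cc(OC)c1CC=C(C)C | intermediate
23 | 4-{2-[3,5-dimethoxy-4-(3-methylbut-2-en-1-yl)phenyl]ethyl}-3-methoxy-2-[(trimethylsilyl)oxy]phenyl acetate | COc1cc(CCc2ccc(OC(C)=O)c(O[Si](C)(C)C)c2OC)cc(OC)c1CC=C(C)C | intermediate (not isolated)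
24 | 4-{2-[3,5-dimethoxy-4-(3-methylbut-2-en-1-yl)phenyl]ethyl}-2-hydroxy-3-methoxyphenyl acetate | COc1cc(CCc2ccc(OC(C)=O)c(O)c2OC)cc(OC)c1CC=C(C)C | target

Total step count: 14
Longest linear sequence: 13 steps (from 1 to 24 through steps 1–5 and 7–14; step 6 is the side branch).

Steps most likely to fail

Step 8. The unmasked chain may fold in the wrong mode: an enol oxygen may capture the ketene to give a pyranone, Claisen attack may occur on the ester, or the open trioxo ester may undergo retro-Claisen cleavage in basic methanol before it cyclises. The fallback sets out from 11 and aromatises before unmasking, so that no free ketene and no open trioxo ester ever exist. Et3N in CH2Cl2 at room temperature should make the vinylogous enolate of the intact dioxinone add through its ring carbon to the remote ketone and, after dehydration, give the acetonide-protected resorcylate 5-{2-[4-(benzyloxy)-2-methoxy-3-(methoxymethoxy)phenyl]ethyl}-7-hydroxy-2,2-dimethyl-4H-1,3-benzodioxin-4-one F1. Hot aqueous KOH in MeOH then opens the acetal-lactone, expels acetone and decarboxylates the liberated acid, and the route is rejoined at 16.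

Step 12. The second lithiation may stall because the lithium phenoxide aggregates, some prenyl bromide may be consumed by O-alkylation of the phenoxide, or deprotonation may stray to another site. The fallback sets out from 16 and fixes the site with a halogen instead of a directed deprotonation. I2 and NaHCO3 in THF/H2O at 0 °C should iodinate the resorcinol between its two hydroxyls, as with resorcinol itself, to give 5-{2-[4-(benzyloxy)-2-methoxy-3-(methoxymethoxy)phenyl]ethyl}-2-iodobenzene-1,3-diol F2. MeI and K2CO3 give 1-(benzyloxy)-4-[2-(4-iodo-3,5-dimethoxyphenyl)ethyl]-3-methoxy-2-(methoxymethoxy)benzene F3. Iodine–lithium exchange with n-BuLi (1.05 equiv) in THF at −78 °C, which is far faster than any deprotonation, and trapping with 19 give 1-(benzyloxy)-4-{2-[3,5-dimethoxy-4-(3-methylbut-2-en-1-yl)phenyl]ethyl}-3-methoxy-2-(methoxymethoxy)benzene F4. The benzyl ether is then cleaved without hydrogen, by electron transfer from lithium 4,4′-di-tert-butylbiphenylide in THF at −78 °C, which leaves the trisubstituted alkene alone, and the route is rejoined at 21.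

Step 14. The acetyl group may move between the two neighbouring oxygens of ring B or be lost while the acetal is cleaved. The fallback sets out from 21 and reverses the order, so that the acetal is removed while no ester is present. Catalytic HCl in MeOH at 40 °C should give the catechol 4-{2-[3,5-dimethoxy-4-(3-methylbut-2-en-1-yl)phenyl]ethyl}-3-methoxybenzene-1,2-diol F5. Its less hindered 4-hydroxyl (the 3-hydroxyl is flanked by OMe and OH) is then acetylated with one equivalent of Ac2O and 2,4,6-collidine in CH2Cl2 at −20 °C, which arrives directly at 24. This variant relies on steric discrimination instead of a protecting group and is therefore held in reserve.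

Further compounds
F1 | step 8 | 5-{2-[4-(benzyloxy)-2-methoxy-3-(methoxymethoxy)phenyl]ethyl}-7-hydroxy-2,2-dimethyl-4H-1,3-benzodioxin-4-one | CC1(C)OC(=O)c2c(CCc3ccc(OCc4ccccc4)c(OCOC)c3OC)cc(O)cc2O1
F2 | step 12 | 5-{2-[4-(benzyloxy)-2-methoxy-3-(methoxymethoxy)phenyl]ethyl}-2-iodobenzene-1,3-diol | Oc1cc(CCc2ccc(OCc3ccccc3)c(OCOC)c2OC)cc(O)c1I
F3 | step 12 | 1-(benzyloxy)-4-[2-(4-iodo-3,5-dimethoxyphenyl)ethyl]-3-methoxy-2-(methoxymethoxy)benzene | COc1cc(CCc2ccc(OCc3ccccc3)c(OCOC)c2OC)cc(OC)c1I
F4 | step 12 | 1-(benzyloxy)-4-{2-[3,5-dimethoxy-4-(3-methylbut-2-en-1-yl)phenyl]ethyl}-3-methoxy-2-(methoxymethoxy)benzene | COc1cc(CCc2ccc(OCc3ccccc3)c(OCOC)c2OC)cc(OC)c1CC=C(C)C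
F5 | step 14 | 4-{2-[3,5-dimethoxy-4-(3-methylbut-2-en-1-yl)phenyl]ethyl}-3-methoxybenzene-1,2-diol | COc1cc(CCc2ccc(O)c(O)c2OC)cc(OC)c1CC=C(C)C
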